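**Retrosynthetic overview** (ring A = chromone benzene ring, ring B = dimethoxyphenyl ring, ring C = pyranone, ring D = oxepine, ring E = dimethylpyran)
1. Ring D is cut at two bonds at once, O–C(isopropylidene) and C2–C1': 19 ⇒ chromone 14 (C2–H, 2-bromoprenyl chain on C3) + 2-iodo-4,5-dimethoxyphenol 16, joined in one flask by C2 zincation, Negishi coupling and palladium-catalysed vinyl etherification.
2. Enabling feature: ring A carries no hydrogen, so C2–H of ring C (next to O1) is the only acidic sp2 C–H. C2 and the brominated vinylic carbon of the C3 chain are 1,4-related and match the ortho C–I/O–H pair of ring B, and each partner has one nucleophilic and one electrophilic end, which fixes the orientation of the annulation.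
3. Ring C: 14 ⇐ aryl ketone 12 + one carbon from DMF-DMA; 12 ⇐ acetophenone 8 + 1,2-dibromo-3-methylbut-2-ene 11 (dianion alkylation), which brings in the isopropylidene vinyl bromide intact.
4. Ring A substituents: ring E by condensation of acetophenone 1 with prenal and oxa-6π closure; the C-prenyl group by O-prenylation and para-Claisen–Cope shift.
5. Order of ring formation: ring E (step 1), ring C (step 6), ring D together with attachment of ring B (step 8). The target has no stereocentre and no stereogenic double bond.

Key step: step 8

**Step 1**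
Reactants: 1 1-(2,4-dihydroxy-6-methoxyphenyl)ethan-1-one; 2 3-methylbut-2-enal
Product: 4 1-(5-hydroxy-7-methoxy-2,2-dimethyl-2H-chromen-6-yl)ethan-1-one (evodionol), via ortho-quinone methide 3 (not isolated)
Conditions: Ca(OH)2, MeOH, 25 °C
Reagents that add atoms: none
Why: Base-mediated condensation of the phenoxide carbon with the enal followed by oxa-6π electrocyclization of the ortho-quinone methide (formal [3+3] chromene annulation) should occur at C3, the carbon flanked by two oxygens, and close through the free 4-hydroxyl because the 2-hydroxyl is tied up in the calcium chelate with the ketone.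

**Step 2**
Reactants: 4 evodionol; 5 1-bromo-3-methylbut-2-ene
Product: 6 1-[7-methoxy-2,2-dimethyl-5-(3-methylbut-2-en-1-yloxy)-2H-chromen-6-yl]ethan-1-one
Conditions: K2CO3, DMF, 60 °C
Reagents that add atoms: none
Why: Williamson etherification of the only phenol with a reactive allylic bromide should give the prenyl ether, the SN2 pathway at the primary carbon keeping the prenyl unit unrearranged.

**Step 3**
Reactants: 6 prenyl ether
Product: 8 1-[5-hydroxy-7-methoxy-2,2-dimethyl-8-(3-methylbut-2-en-1-yl)-2H-chromen-6-yl]ethan-1-one, via ortho-dienone 7 (not isolated)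
Conditions: PhNEt2, 200 °C, sealed tube
Reagents that add atoms: none
Why: Aromatic Claisen rearrangement onto a blocked ortho carbon followed by Cope rearrangement to the only free ring position (para, C8) and tautomerization (para-Claisen–Cope sequence) should deliver the normal prenyl group, because two successive [3,3] shifts invert the allyl unit twice.

**Step 4**
Reactants: 9 3-methylbuta-1,2-diene
Product: 11 1,2-dibromo-3-methylbut-2-ene, via 2,3-dibromo-3-methylbut-1-ene 10 (not isolated)
Conditions: Br2, CH2Cl2, −78 °C to 25 °C, then 40 °C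
Reagents that add atoms: bromine, BrBr
Why: Electrophilic addition of bromine to the central allene carbon through a 2-bromoallyl cation should give the tertiary allylic bromide first, which equilibrates by allylic 1,3-bromide shift to the primary bromide with the tetrasubstituted double bond.

**Step 5**
Reactants: 8 prenylated acetophenone; 11 1,2-dibromo-3-methylbut-2-ene
Product: 12 4-bromo-1-[5-hydroxy-7-methoxy-2,2-dimethyl-8-(3-methylbut-2-en-1-yl)-2H-chromen-6-yl]-5-methylhex-4-en-1-one
Conditions: LiN(SiMe3)2 (2.3 equiv), THF, −78 to 0 °C; then 11, −78 to 0 °C; aq. NH4Cl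
Reagents that add atoms: none
Why: Enolate alkylation of the phenoxide–enolate dianion should occur at carbon, the more nucleophilic site, by SN2 displacement of the primary allylic bromide, while the vinylic bromide is inert.

**Step 6**
Reactants: 12 aryl ketone
Product: 14 3-(2-bromo-3-methylbut-2-en-1-yl)-5-methoxy-8,8-dimethyl-6-(3-methylbut-2-en-1-yl)-4H,8H-pyrano[2,3-f]chromen-4-one, via enaminone 13 (not isolated)
Conditions: Me2NCH(OMe)2, toluene, 110 °C
Reagents that add atoms: N,N-dimethylformamide dimethyl acetal, COC(OC)N(C)C
Why: Aminomethylenation of the ketone α-methylene followed by addition–elimination of the ortho-hydroxyl on the enaminone (enaminone route to 3-substituted chromones) should close ring C and leave C2 as a C–H position.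

**Step 7**
Reactants: 15 3,4-dimethoxyphenol
Product: 16 2-iodo-4,5-dimethoxyphenol
Conditions: NIS, MeCN, 0 °C
Reagents that add atoms: N-iodosuccinimide, O=C1CCC(=O)N1I
Why: Electrophilic aromatic iodination should take place at C6, which is ortho to the hydroxyl, para to a methoxy group and less hindered than C2.

**Step 8**
Reactants: 14 chromone; 16 2-iodo-4,5-dimethoxyphenol
Product: 19 CNP0192589.0 (isopropylidene-oxepine-bridged 4',5'-dimethoxyflavone of the 5-methoxy-6-prenyl-pyrano[2,3-f]chromen-4-one series), via chromon-2-ylzinc chloride 17 (not isolated), via open biaryl bromophenol 18 (not isolated)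
Conditions: TMPZnCl·LiCl (1.2 equiv), THF, 25 °C; then 16 premixed with NaH, Pd2(dba)3 (2.5 mol %), tBuXPhos (10 mol %), THF–toluene, 25 °C, then 100 °C
Reagents that add atoms: none
Why: The zinc amide should remove the C2 proton of ring C to give 17; zerovalent palladium then inserts into the C–I bond of the sodium phenoxide of 16 at 25 °C, and transmetalation from zinc with C–C reductive elimination joins C2 to C1' of ring B to give 18; on heating, zerovalent palladium inserts into the vinylic C–Br bond, the tethered phenoxide replaces bromide on divalent palladium, and C–O reductive elimination forms the enol ether. The closest known reaction types are C2 zincation of chromones with TMP zinc amides followed by Negishi arylation, Negishi coupling in the presence of unprotected phenols, and palladium-catalysed etherification of vinyl halides with phenols run in tandem with a C–C cross-coupling; only their telescoping into a (4+3) annulation is new. Ring D is closed at its O–C(vinyl) bond by reductive elimination from an eight-membered oxapalladacycle, after its C2–C1' bond has been made intermolecularly. No stereocentre is formed, and the isopropylidene double bond is carried unchanged from 11, so neither its position nor its geometry is in question. The step needs site-selective metalation, which is secured because ring A has no C–H and C2–H is the only sp2 C–H next to O1, and it needs the aryl iodide to react before the vinyl bromide, which the hindered tetrasubstituted bromide should ensure at 25 °C. The orientation of the annulation is fixed because the chromone offers C2–Zn and C–Br while the phenol offers C–I and O−, so only the C2–C1' and O–C(vinyl) pairings are possible, and coupling within 17 would require a four-membered ring.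

**Compound list**
1 | 1-(2,4-dihydroxy-6-methoxyphenyl)ethan-1-one | CC(=O)c1c(O)cc(O)cc1OC | starting material
2 | 3-methylbut-2-enal | CC(C)=CC=O | starting material
3 | (6Z)-4-acetyl-5-hydroxy-3-methoxy-6-(3-methylbut-2-en-1-ylidene)cyclohexa-2,4-dien-1-one (ortho-quinone methide) | CC(=O)C1=C(O)/C(=C/C=C(C)C)C(=O)C=C1OC | intermediate
4 | 1-(5-hydroxy-7-methoxy-2,2-dimethyl-2H-chromen-6-yl)ethan-1-one (evodionol) | CC(=O)c1c(O)c2C=CC(C)(C)Oc2cc1OC | intermediate
5 | 1-bromo-3-methylbut-2-ene | CC(C)=CCBr | starting material
6 | 1-[7-methoxy-2,2-dimethyl-5-(3-methylbut-2-en-1-yloxy)-2H-chromen-6-yl]ethan-1-one | CC(=O)c1c(OCC=C(C)C)c2C=CC(C)(C)Oc2cc1OC | intermediate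
7 | rac-6-acetyl-7-methoxy-2,2-dimethyl-6-(2-methylbut-3-en-2-yl)-2H-chromen-5(6H)-one (ortho-dienone, racemic) | CC(=O)C1(C(C)(C)C=C)C(=O)C2=C(OC(C)(C)C=C2)C=C1OC | intermediate
8 | 1-[5-hydroxy-7-methoxy-2,2-dimethyl-8-(3-methylbut-2-en-1-yl)-2H-chromen-6-yl]ethan-1-one | CC(=O)c1c(O)c2C=CC(C)(C)Oc2c(CC=C(C)C)c1OC | intermediate
9 | 3-methylbuta-1,2-diene | CC(C)=C=C | starting material
10 | 2,3-dibromo-3-methylbut-1-ene | CC(C)(Br)C(Br)=C | intermediate
11 | 1,2-dibromo-3-methylbut-2-ene | CC(C)=C(Br)CBr | intermediate
12 | 4-bromo-1-[5-hydroxy-7-methoxy-2,2-dimethyl-8-(3-methylbut-2-en-1-yl)-2H-chromen-6-yl]-5-methylhex-4-en-1-one | CC(C)=C(Br)CCC(=O)c1c(O)c2C=CC(C)(C)Oc2c(CC=C(C)C)c1OC | intermediate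
13 | (E)-4-bromo-2-[(dimethylamino)methylidene]-1-[5-hydroxy-7-methoxy-2,2-dimethyl-8-(3-methylbut-2-en-1-yl)-2H-chromen-6-yl]-5-methylhex-4-en-1-one (enaminone) | CN(C)/C=C(\CC(Br)=C(C)C)C(=O)c1c(O)c2C=CC(C)(C)Oc2c(CC=C(C)C)c1OC | intermediate
14 | 3-(2-bromo-3-methylbut-2-en-1-yl)-5-methoxy-8,8-dimethyl-6-(3-methylbut-2-en-1-yl)-4H,8H-pyrano[2,3-f]chromen-4-one | COc1c(CC=C(C)C)c2OC(C)(C)C=Cc2c2occ(CC(Br)=C(C)C)c(=O)c12 | intermediate
15 | 3,4-dimethoxyphenol | COc1ccc(O)cc1OC | starting material
16 | 2-iodo-4,5-dimethoxyphenol | COc1cc(O)c(I)cc1OC | intermediate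
17 | [3-(2-bromo-3-methylbut-2-en-1-yl)-5-methoxy-8,8-dimethyl-6-(3-methylbut-2-en-1-yl)-4-oxo-4H,8H-pyrano[2,3-f]chromen-2-yl]zinc chloride (LiCl complex) | COc1c(CC=C(C)C)c2OC(C)(C)C=Cc2c2oc([Zn]Cl)c(CC(Br)=C(C)C)c(=O)c12 | intermediate
18 | 3-(2-bromo-3-methylbut-2-en-1-yl)-2-(2-hydroxy-4,5-dimethoxyphenyl)-5-methoxy-8,8-dimethyl-6-(3-methylbut-2-en-1-yl)-4H,8H-pyrano[2,3-f]chromen-4-one | COc1cc(O)c(cc1OC)-c1oc2c3C=CC(C)(C)Oc3c(CC=C(C)C)c(OC)c2c(=O)c1CC(Br)=C(C)C | intermediate
19 | CNP0192589.0 (isopropylidene-oxepine-bridged 4',5'-dimethoxyflavone of the 5-methoxy-6-prenyl-pyrano[2,3-f]chromen-4-one series) | COc1cc2c(cc1OC)-c1oc3c4c(c(CC=C(C)C)c(OC)c3c(=O)c1CC(=C(C)C)O2)OC(C)(C)C=C4 | target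

**Step count and risks**
Total steps: 8. Longest linear sequence: 6 (steps 1, 2, 3, 5, 6, 8).

Steps most likely to fail:

1. Step 8. The final C–O reductive elimination from the hindered tetrasubstituted vinylpalladium may be slower than protodemetalation of the zinc reagent or β-hydride elimination of the vinylpalladium to an allene, so the cascade may stop at or divert from the open biaryl stage. The fallback builds ring C in the classical way and closes ring D with copper. It sets out from 12 and rejoins the route at 18. The dianion of 12 (LiN(SiMe3)2, THF) would be C-acylated with methyl 2-(methoxymethoxy)-4,5-dimethoxybenzoate F1 (prepared from methyl 2-hydroxy-4,5-dimethoxybenzoate and chloromethyl methyl ether) to give the racemic 1,3-diketone F2. TsOH in MeOH at 60 °C should close the pyranone through the free ring-A hydroxyl (flavone closure at O1–C2) and then cleave the MOM ether to give 18. Isolated 18 would be closed to 19 by Ullmann-type vinyl etherification with CuI, 1,10-phenanthroline and Cs2CO3 in toluene at 110 °C.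

2. Step 3. At 200 °C the prenyl ether may be cleaved with loss of the C5 unit, the sequence may stop after the first sigmatropic shift, or the chromene may degrade thermally. The fallback replaces the sigmatropic route by halogenation and cross-coupling. It sets out from 4 and rejoins the route at 8. Iodination of 4 with NIS in MeCN at the only free ring position (para to the hydroxyl) should give 1-(5-hydroxy-8-iodo-7-methoxy-2,2-dimethyl-2H-chromen-6-yl)ethan-1-one F3. Stille coupling of F3 with tributyl(3-methylbut-2-en-1-yl)stannane (Pd(PPh3)4, DMF, 80 °C) should give 8.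

3. Step 1. Condensation may occur at C5 instead of C3, or ring closure may go through the chelated 2-hydroxyl, so regioisomeric chromenes could form. The fallback fixes the ring oxygen first and forms the C–C bond by a sigmatropic shift. It sets out from 1 and rejoins the route at 4. Selective O-alkylation of the non-chelated 4-hydroxyl of 1 with 3-chloro-3-methylbut-1-yne (K2CO3, KI, catalytic CuI, acetone) should give 1-[2-hydroxy-6-methoxy-4-(2-methylbut-3-yn-2-yloxy)phenyl]ethan-1-one F4. Heating F4 in xylene at 140 °C (aryl propargyl ether Claisen rearrangement, 1,5-hydrogen shift, oxa-6π closure) should give 4, the rearrangement being directed to C3 by the bond fixation of the chelated ortho-hydroxy ketone.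

**Further compounds**
F1 | step 8 | methyl 2-(methoxymethoxy)-4,5-dimethoxybenzoate | COCOc1cc(OC)c(OC)cc1C(=O)OC
F2 | step 8 | rac-2-(2-bromo-3-methylbut-2-en-1-yl)-1-[5-hydroxy-7-methoxy-2,2-dimethyl-8-(3-methylbut-2-en-1-yl)-2H-chromen-6-yl]-3-[2-(methoxymethoxy)-4,5-dimethoxyphenyl]propane-1,3-dione | COCOc1cc(OC)c(OC)cc1C(=O)C(CC(Br)=C(C)C)C(=O)c1c(O)c2C=CC(C)(C)Oc2c(CC=C(C)C)c1OC
F3 | step 3 | 1-(5-hydroxy-8-iodo-7-methoxy-2,2-dimethyl-2H-chromen-6-yl)ethan-1-one | CC(=O)c1c(O)c2C=CC(C)(C)Oc2c(I)c1OC
F4 | step 1 | 1-[2-hydroxy-6-methoxy-4-(2-methylbut-3-yn-2-yloxy)phenyl]ethan-1-one | CC(=O)c1c(O)cc(OC(C)(C)C#C)cc1OC
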